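**Retrosynthetic overview**

1. Target ⇐ desilylation ⇐ ring contraction. Ring A (C10, C1, C2, C3, C4, C5) is made last from the cycloheptane C10–C1–C2–C3–C4–C5–C6 by a semipinacol 1,2-shift of C10 from C6 to C5. This forms the C5–C10 bond, the C5 stereocentre and the C6 aldehyde beside the C4 acetate.
2. Enabling feature: on the seven-membered ring the C6 hydroxyl is trans to a C5 mesylate (ring bond C6–C10 antiperiplanar to C5–O, H6 syn to the leaving group). C6 carries H and so ends as CHO, and the cis C4 acetate can neither participate nor donate. The array comes from syn-dihydroxylation of C4=C5.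
3. Rings C and D (bicyclo[3.2.1]octane C8, C9, C11–C16) ⇐ palladium-mediated cycloalkenylation of the C15 methyl ketone onto C12=C13 ⇐ Diels–Alder reaction of butadiene with the α-acetyl α,β-unsaturated spiro δ-lactone (sets C8 and C9).
4. Spiro lactone ⇐ acetoacetylation/Knoevenagel condensation at C20/C9. Cycloheptene ⇐ ring-closing metathesis at C4=C5. Quaternary C10 ⇐ Fráter–Seebach hydroxymethylation relayed from the disposable C6 carbinol (Evans aldol with acrolein). C3 ⇐ CBS reduction.
5. Order of ring formation: seven-membered carbocycle → δ-lactone → ring C → ring D → ring A (by contraction).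

Key step: step 23

Remark on the chemistry: locants C1–C20 are those of the ent-kaurane skeleton of the target (ring A = C10, C1, C2, C3, C4, C5; C6 = aldehyde carbon; C7 = lactone carbonyl; C20 = lactone CH2; C18 = methyl on C4; C17 = exocyclic methylene carbon). Monomeric formaldehyde from cracked paraformaldehyde is taken as a commercial starting material. TBS = tert-butyldimethylsilyl, TES = triethylsilyl.

**Route**

Step 1
Reactants: 1 methyl 5-chloro-5-oxopentanoate; 2 isopropenylmagnesium bromide
Product: 3 methyl 6-methyl-5-oxohept-6-enoate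
Conditions: CuI (5 mol%), THF, −78 °C, slow addition of 2 (1.0 equiv)
Reagents that add atoms: none
Why: Copper-catalysed acylation of a Grignard reagent by an acid chloride is much faster than attack on the methyl ester at −78 °C and should stop at the isopropenyl ketone; no stereocentre is formed.

Step 2
Reactants: 3 methyl 6-methyl-5-oxohept-6-enoate
Product: 4 methyl (5S)-5-hydroxy-6-methylhept-6-enoate
Conditions: (R)-2-methyl-CBS-oxazaborolidine (10 mol%), catecholborane, toluene, −78 °C; aqueous work-up
Reagents that add atoms: none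
Why: Corey–Bakshi–Shibata reduction, with the isopropenyl group as the large substituent, should deliver hydride to one ketone face and set C3 as (S).

Step 3
Reactants: 4 methyl (5S)-5-hydroxy-6-methylhept-6-enoate
Product: 5 methyl (5S)-5-(tert-butyldimethylsilyloxy)-6-methylhept-6-enoate
Conditions: tert-butyldimethylsilyl chloride, imidazole, DMF, 0 °C to rt (directly after step 2)
Reagents that add atoms: tert-butyldimethylsilyl chloride, CC(C)(C)[Si](C)(C)Cl
Why: Imidazole-promoted silyl ether formation blocks δ-lactonisation and turns the C3 oxygen into the bulky group that later steers the osmylation; the stereocentre is untouched.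

Step 4
Reactants: 5 methyl (5S)-5-(tert-butyldimethylsilyloxy)-6-methylhept-6-enoate
Product: 6 (5S)-5-(tert-butyldimethylsilyloxy)-6-methylhept-6-enoic acid
Conditions: LiOH, THF/MeOH/H2O, rt; then aqueous HCl to pH 4
Reagents that add atoms: lithium hydroxide, [Li+].[OH-]
Why: Saponification of the unhindered methyl ester should leave the silyl ether and the alkene unchanged.

Step 5
Reactants: 6 (5S)-5-(tert-butyldimethylsilyloxy)-6-methylhept-6-enoic acid; 7 (4R)-4-benzyl-1,3-oxazolidin-2-one
Product: 9 (4R)-4-benzyl-3-[(5S)-5-(tert-butyldimethylsilyloxy)-6-methylhept-6-enoyl]-1,3-oxazolidin-2-one, via mixed pivalic anhydride 8 (not isolated)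
Conditions: pivaloyl chloride, Et3N, THF, −20 °C; then 7, LiCl, rt
Reagents that add atoms: none
Why: Mixed-anhydride activation followed by LiCl-assisted N-acylation is the standard loading of an Evans oxazolidinone and should not disturb the allylic silyl ether.

Step 6
Reactants: 9 (4R)-4-benzyl-3-[(5S)-5-(tert-butyldimethylsilyloxy)-6-methylhept-6-enoyl]-1,3-oxazolidin-2-one; 10 acrolein
Product: 12 (4R)-4-benzyl-3-[(2R,3S)-2-[(3S)-3-(tert-butyldimethylsilyloxy)-4-methylpent-4-en-1-yl]-3-hydroxypent-4-enoyl]-1,3-oxazolidin-2-one, via boron Z-enolate 11 (not isolated)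
Conditions: Bu2BOTf, iPr2NEt, CH2Cl2, −78 to 0 °C; then 10, −78 °C; MeOH, pH 7 buffer, H2O2 work-up
Reagents that add atoms: none
Why: Evans syn-aldol reaction: the Z-boron enolate of the (R)-auxiliary adds to acrolein through a Zimmerman–Traxler chair and should set C6 as (S) (and C10, erased later, as (R)).

Step 7
Reactants: 12 the Evans aldol adduct
Product: 13 methyl (2R,3S)-2-[(3S)-3-(tert-butyldimethylsilyloxy)-4-methylpent-4-en-1-yl]-3-hydroxypent-4-enoate
Conditions: NaOMe (1.1 equiv), MeOH/CH2Cl2, −10 °C; aqueous NH4Cl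
Reagents that add atoms: sodium methoxide, [Na+].[O-]C
Why: Methanolysis of the imide (transesterification) gives the ester needed for dianion chemistry and returns the auxiliary; at −10 °C retro-aldol cleavage should not compete.

Step 8
Reactants: 13 the β-hydroxy methyl ester; 14 formaldehyde
Product: 16 methyl (2S,3S)-2-[(3S)-3-(tert-butyldimethylsilyloxy)-4-methylpent-4-en-1-yl]-3-hydroxy-2-(hydroxymethyl)pent-4-enoate, via dilithium dianion 15 (not isolated)
Conditions: LiN(iPr)2 (2.3 equiv), THF, −78 to −20 °C; then 14 (gas), −78 °C; aqueous NH4Cl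
Reagents that add atoms: none
Why: Fráter–Seebach alkylation: in the lithium-chelated alkoxide–enolate formaldehyde should attack C10 anti to the C6 alkoxide, so the disposable C6 carbinol relays its configuration to the quaternary C10 (S; new CH2OH = C20, ester carbon = C9).

Step 9
Reactants: 16 the acyclic diol ester
Product: 17 methyl (1S,2S,5S)-5-(tert-butyldimethylsilyloxy)-2-hydroxy-1-(hydroxymethyl)-4-methylcyclohept-3-ene-1-carboxylate
Conditions: second-generation Hoveyda–Grubbs catalyst (10 mol%), toluene (5 mM), 80 °C, argon sparge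
Reagents that add atoms: none
Why: Ring-closing metathesis should form the trisubstituted C4=C5 alkene of the seven-membered ring; the free allylic C6 hydroxyl speeds loading at the vinyl group and loss of ethylene drives the closure.

Step 10
Reactants: 17 the cycloheptene diol ester
Product: 18 methyl (1S,2S,5S)-5-(tert-butyldimethylsilyloxy)-4-methyl-2-(triethylsilyloxy)-1-[(triethylsilyloxy)methyl]cyclohept-3-ene-1-carboxylate
Conditions: triethylsilyl triflate (2.5 equiv), 2,6-lutidine, CH2Cl2, −78 to 0 °C
Reagents that add atoms: triethylsilyl trifluoromethanesulfonate, CC[Si](CC)(CC)OS(=O)(=O)C(F)(F)F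
Why: Silylation with the reactive triflate should protect the hindered secondary C6 hydroxyl and the primary C20 hydroxyl in one operation.

Step 11
Reactants: 18 the bis(triethylsilyl) ester
Product: 19 the C9 primary alcohol (CO2Me of 18 reduced to CH2OH; silyl ethers and configurations as in 18)
Conditions: iBu2AlH (3 equiv), CH2Cl2, −78 to 0 °C; aqueous potassium sodium tartrate
Reagents that add atoms: none
Why: Hydride reduction of the neopentyl ester to the alcohol is compatible with the three silyl ethers and the alkene.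

Step 12
Reactants: 19 the C9 primary alcohol
Product: 20 the C9 aldehyde (CH2OH of 19 oxidised to CHO)
Conditions: Dess–Martin periodinane, NaHCO3, CH2Cl2, rt
Reagents that add atoms: none
Why: Dess–Martin oxidation should give the non-enolisable aldehyde under buffered, neutral conditions.

Step 13
Reactants: 20 the C9 aldehyde
Product: 21 the β-hydroxy aldehyde (primary C20 triethylsilyl ether of 20 cleaved; C6-OTES and C3-OTBS kept)
Conditions: HF·pyridine, pyridine, THF, 0 °C
Reagents that add atoms: none
Why: Selective desilylation: the primary triethylsilyl ether should be cleaved much faster than the hindered secondary triethylsilyl and tert-butyldimethylsilyl ethers.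

Step 14
Reactants: 21 the β-hydroxy aldehyde; 22 2,2,6-trimethyl-4H-1,3-dioxin-4-one
Product: 24 the spiro dienophile (3-acetyl-5,6-dihydro-2H-pyran-2-one spiro-fused at its C5 = C10 to the cycloheptene that carries C3-OTBS, C4 methyl, C4=C5 and C6-OTES), via C20 acetoacetate 23 (not isolated)
Conditions: 22 (1.5 equiv), toluene, 110 °C; then piperidine (20 mol%), AcOH (20 mol%), 4 Å molecular sieves, CH2Cl2, rt
Reagents that add atoms: none
Why: Thermal retro-[4+2] of the dioxinone gives acetylketene, which acylates the only free hydroxyl (C20); amine-catalysed intramolecular Knoevenagel condensation onto the C9 aldehyde should then close the α-acetyl-α,β-unsaturated δ-lactone.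

Step 15
Reactants: 24 the spiro dienophile; 25 buta-1,3-diene
Product: 26 the Diels–Alder adduct (cis-fused cyclohexene ring C with C12=C13 on the δ-lactone; acetyl on quaternary C8)
Conditions: 25 (excess), ZnCl2 (1 equiv), CH2Cl2, 0 °C to rt, sealed tube
Reagents that add atoms: none
Why: Lewis-acid-promoted Diels–Alder reaction: ZnCl2 chelates the β-keto lactone, butadiene should add to the C8=C9 face anti to the C6 silyl ether flank of the spiro centre (sets C9), and suprafacial addition leaves the acetyl group cis to H9 at the new quaternary C8.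

Step 16
Reactants: 26 the Diels–Alder adduct
Product: 28 the bicyclo[3.2.1]octenone (C16–C13 bond formed, C15 ketone, C11=C12), via trimethylsilyl enol ether 27 (not isolated)
Conditions: trimethylsilyl triflate, Et3N, CH2Cl2, 0 °C; then Pd(OAc)2 (1.1 equiv), MeCN, rt
Reagents that add atoms: none
Why: Palladium-mediated cycloalkenylation (Saegusa–Ito-type cyclisation of a 2-silyloxy-1,5-diene): C16 of the enol silane should add 5-exo to C13 on the face of the axial acyl group (C13 is fixed by the bridge) and β-hydride elimination towards C11 gives the enone-free bicycle; the enol silane has no β-hydrogen for simple dehydrogenation.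

Step 17
Reactants: 28 the bicyclo[3.2.1]octenone
Product: 29 the saturated bicyclo[3.2.1]octanone (C11–C12 single bond)
Conditions: H2 (1 atm), RhCl(PPh3)3 (5 mol%), benzene, rt
Reagents that add atoms: none
Why: Homogeneous hydrogenation should reduce the cis-disubstituted C11=C12 alkene and leave the hindered trisubstituted C4=C5 alkene untouched.

Step 18
Reactants: 29 the saturated bicyclo[3.2.1]octanone
Product: 30 the C4,C5 cis-diol (both hydroxyls on the face of the C20 arm, trans to C3-OTBS and C6-OTES)
Conditions: OsO4 (10 mol%), N-methylmorpholine N-oxide, acetone/H2O, 40 °C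
Reagents that add atoms: N-methylmorpholine N-oxide, C[N+]1([O-])CCOCC1; water, O
Why: Catalytic syn-dihydroxylation (Upjohn conditions): OsO4 should add to the C4=C5 face anti to both allylic silyl ethers and to the bulky C9 flank of the spiro centre, which sets C4 and C5.

Step 19
Reactants: 30 the C4,C5 cis-diol
Product: 31 the C5 mesylate (tertiary C4 hydroxyl free)
Conditions: methanesulfonyl chloride, Et3N, CH2Cl2, 0 °C
Reagents that add atoms: methanesulfonyl chloride, CS(=O)(=O)Cl
Why: Sulfonylation via sulfene should convert only the secondary C5 hydroxyl into the leaving group; the tertiary C4 hydroxyl does not react.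

Step 20
Reactants: 31 the C5 mesylate
Product: 32 the C4 acetate C5 mesylate
Conditions: Ac2O, DMAP, Et3N, CH2Cl2, 40 °C
Reagents that add atoms: acetic anhydride, CC(=O)OC(C)=O
Why: DMAP-catalysed acylation of the tertiary alcohol installs the C4 acetate of the target and removes this oxygen as a competing donor in the rearrangement; the cis mesylate cannot be displaced by it.

Step 21
Reactants: 32 the C4 acetate C5 mesylate
Product: 33 the α-methylene ketone (C16=C17 exocyclic enone)
Conditions: N,N,N′,N′-tetramethylmethanediamine, Ac2O, DMF, 95 °C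
Reagents that add atoms: N,N,N′,N′-tetramethylmethanediamine, CN(C)CN(C)C
Why: α-Methylenation by in situ Mannich condensation and elimination: C16 is the only enolisable position of the C15 ketone because C8 is quaternary.

Step 22
Reactants: 33 the α-methylene ketone
Product: 34 the C6 alcohol (C6-OH trans to C5-OMs; C3-OTBS kept)
Conditions: HF·pyridine, pyridine, THF, 0 °C to rt
Reagents that add atoms: none
Why: Selective desilylation: buffered HF·pyridine should remove the triethylsilyl ether at C6 in the presence of the more robust tert-butyldimethylsilyl ether.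

Step 23
Reactants: 34 the C6 alcohol
Product: 36 the 3-O-TBS ether of the target (ring A formed, C6 aldehyde), via aluminium alkoxide 35 (not isolated)
Conditions: Et2AlCl (1.2 equiv), CH2Cl2, −78 °C; then −78 to −20 °C; aqueous potassium sodium tartrate
Reagents that add atoms: none
Why: Et2AlCl converts the C6 hydroxyl into an aluminium alkoxide whose oxygen pushes the C6–C10 σ-bond onto C5 while aluminium assists departure of the mesylate, so C10 shifts from C6 to C5 and C6 is left as the aldehyde; this is the organoaluminium-promoted pinacol-type (semipinacol) rearrangement of β-mesyloxy alcohols in its ring-contracting form, as known for trans-2-sulfonyloxy cycloalkanols. Ring A (C10, C1, C2, C3, C4, C5) is closed by this suprafacial 1,2-alkyl shift, a contraction of the cycloheptane by extrusion of C6 (formally a 3-exo-tet displacement at C5 by the C6–C10 bond), not by cyclisation of a chain. C5 is the only new stereocentre and forms with inversion, so it is dictated by the C5–OMs configuration from the syn-dihydroxylation (formyl cis to the C4 acetate), while C10 migrates with retention and keeps the C9/C20 arrangement fixed in step 8. The step needs migration of C10 in preference to hydride shift, epoxide closure and acetate participation: H6 is syn to the leaving group and cannot migrate, the trans-diequatorial O6/OMs pair places the ring bond C6–C10 antiperiplanar to C5–O, the aluminium alkoxide is a poor nucleophile for epoxide formation, and the C4 acetate is cis to the mesylate and, being acylated, is no competing donor. The low temperature and the weakly nucleophilic ethyl groups of Et2AlCl should leave the exocyclic enone, the lactone and the new aldehyde untouched.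

Step 24
Reactants: 36 the 3-O-TBS ether of the target
Product: 37 CNP0199571.1 (target)
Conditions: HF·pyridine (excess), THF, rt
Reagents that add atoms: none
Why: Fluoride-mediated desilylation under mildly acidic conditions should free the C3 hydroxyl without base, so that neither β-elimination of the C4 acetate nor acyl migration is triggered.

**Compound list**

1 | methyl 5-chloro-5-oxopentanoate | COC(=O)CCCC(=O)Cl | starting material
2 | isopropenylmagnesium bromide | C=C(C)[Mg]Br | starting material
3 | methyl 6-methyl-5-oxohept-6-enoate | COC(=O)CCCC(=O)C(C)=C | intermediate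
4 | methyl (5S)-5-hydroxy-6-methylhept-6-enoate | COC(=O)CCC[C@H](O)C(C)=C | intermediate
5 | methyl (5S)-5-(tert-butyldimethylsilyloxy)-6-methylhept-6-enoate | COC(=O)CCC[C@H](O[Si](C)(C)C(C)(C)C)C(C)=C | intermediate
6 | (5S)-5-(tert-butyldimethylsilyloxy)-6-methylhept-6-enoic acid | OC(=O)CCC[C@H](O[Si](C)(C)C(C)(C)C)C(C)=C | intermediate
7 | (4R)-4-benzyl-1,3-oxazolidin-2-one | O=C1N[C@H](Cc2ccccc2)CO1 | starting material
8 | mixed pivalic anhydride of 6 | CC(C)(C)C(=O)OC(=O)CCC[C@H](O[Si](C)(C)C(C)(C)C)C(C)=C | intermediate (not isolated)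
9 | (4R)-4-benzyl-3-[(5S)-5-(tert-butyldimethylsilyloxy)-6-methylhept-6-enoyl]-1,3-oxazolidin-2-one | O=C1OC[C@@H](Cc2ccccc2)N1C(=O)CCC[C@H](O[Si](C)(C)C(C)(C)C)C(C)=C | intermediate
10 | acrolein (prop-2-enal) | C=CC=O | starting material
11 | dibutylboron Z-enolate of 9 | CCCCB(CCCC)O/C(N1[C@H](Cc2ccccc2)COC1=O)=C\CC[C@H](O[Si](C)(C)C(C)(C)C)C(C)=C | intermediate (not isolated)
12 | (4R)-4-benzyl-3-[(2R,3S)-2-[(3S)-3-(tert-butyldimethylsilyloxy)-4-methylpent-4-en-1-yl]-3-hydroxypent-4-enoyl]-1,3-oxazolidin-2-one | O=C1OC[C@@H](Cc2ccccc2)N1C(=O)[C@@H]([C@@H](O)C=C)CC[C@H](O[Si](C)(C)C(C)(C)C)C(C)=C | intermediate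
13 | methyl (2R,3S)-2-[(3S)-3-(tert-butyldimethylsilyloxy)-4-methylpent-4-en-1-yl]-3-hydroxypent-4-enoate | COC(=O)[C@@H]([C@@H](O)C=C)CC[C@H](O[Si](C)(C)C(C)(C)C)C(C)=C | intermediate
14 | formaldehyde (monomer from paraformaldehyde) | C=O | starting material
15 | dilithium alkoxide–enolate of 13 (enolate geometry not specified) | [Li+].[Li+].COC([O-])=C(CC[C@H](O[Si](C)(C)C(C)(C)C)C(C)=C)[C@@H]([O-])C=C | intermediate (not isolated)
16 | methyl (2S,3S)-2-[(3S)-3-(tert-butyldimethylsilyloxy)-4-methylpent-4-en-1-yl]-3-hydroxy-2-(hydroxymethyl)pent-4-enoate | COC(=O)[C@@]([C@@H](O)C=C)(CC[C@H](O[Si](C)(C)C(C)(C)C)C(C)=C)CO | intermediate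
17 | methyl (1S,2S,5S)-5-(tert-butyldimethylsilyloxy)-2-hydroxy-1-(hydroxymethyl)-4-methylcyclohept-3-ene-1-carboxylate | COC(=O)[C@@]1(CC[C@H](O[Si](C)(C)C(C)(C)C)C(C)=C[C@@H]1O)CO | intermediate
18 | methyl (1S,2S,5S)-5-(tert-butyldimethylsilyloxy)-4-methyl-2-(triethylsilyloxy)-1-[(triethylsilyloxy)methyl]cyclohept-3-ene-1-carboxylate | COC(=O)[C@@]1(CC[C@H](O[Si](C)(C)C(C)(C)C)C(C)=C[C@@H]1O[Si](CC)(CC)CC)CO[Si](CC)(CC)CC | intermediate
19 | C9 primary alcohol: cycloheptene of 18 with CH2OH in place of CO2Me | OC[C@@]1(CC[C@H](O[Si](C)(C)C(C)(C)C)C(C)=C[C@@H]1O[Si](CC)(CC)CC)CO[Si](CC)(CC)CC | intermediate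
20 | C9 aldehyde: cycloheptene of 18 with CHO in place of CO2Me | O=C[C@@]1(CC[C@H](O[Si](C)(C)C(C)(C)C)C(C)=C[C@@H]1O[Si](CC)(CC)CC)CO[Si](CC)(CC)CC | intermediate
21 | β-hydroxy aldehyde: 20 with free C20 hydroxymethyl | O=C[C@@]1(CC[C@H](O[Si](C)(C)C(C)(C)C)C(C)=C[C@@H]1O[Si](CC)(CC)CC)CO | intermediate
22 | 2,2,6-trimethyl-4H-1,3-dioxin-4-one | CC1=CC(=O)OC(C)(C)O1 | starting material
23 | C20 acetoacetate of 21 | O=C[C@@]1(CC[C@H](O[Si](C)(C)C(C)(C)C)C(C)=C[C@@H]1O[Si](CC)(CC)CC)COC(=O)CC(C)=O | intermediate (not isolated)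
24 | spiro dienophile: 3-acetyl-5,6-dihydro-2H-pyran-2-one spiro-fused at C5 (= C10) to the cycloheptene (C3-OTBS, C4 methyl, C4=C5, C6-OTES) | CC(=O)C1=C[C@@]2(CC[C@H](O[Si](C)(C)C(C)(C)C)C(C)=C[C@@H]2O[Si](CC)(CC)CC)COC1=O | intermediate
25 | buta-1,3-diene | C=CC=C | starting material
26 | Diels–Alder adduct: cis-fused cyclohexene (C12=C13) δ-lactone with acetyl on C8, spiro cycloheptene as in 24 | CC(=O)[C@]12CC=CC[C@H]1[C@@]3(CC[C@H](O[Si](C)(C)C(C)(C)C)C(C)=C[C@@H]3O[Si](CC)(CC)CC)COC2=O | intermediate
27 | trimethylsilyl enol ether of 26 (C15(OSiMe3)=C16H2) | C=C(O[Si](C)(C)C)[C@]12CC=CC[C@H]1[C@@]3(CC[C@H](O[Si](C)(C)C(C)(C)C)C(C)=C[C@@H]3O[Si](CC)(CC)CC)COC2=O | intermediate (not isolated)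
28 | bicyclo[3.2.1]octenone lactone: C16–C13 bond, C15 ketone, C11=C12; spiro cycloheptene as in 24 | C1C(=O)[C@]23C[C@H]1C=C[C@H]2[C@@]1(CC[C@H](O[Si](C)(C)C(C)(C)C)C(C)=C[C@@H]1O[Si](CC)(CC)CC)COC3=O | intermediate
29 | saturated bicyclo[3.2.1]octanone lactone (C11–C12 reduced) | C1C(=O)[C@]23C[C@H]1CC[C@H]2[C@@]1(CC[C@H](O[Si](C)(C)C(C)(C)C)C(C)=C[C@@H]1O[Si](CC)(CC)CC)COC3=O | intermediate
30 | C4,C5 cis-diol of 29 (hydroxyls trans to C3-OTBS and C6-OTES) | C1C(=O)[C@]23C[C@H]1CC[C@H]2[C@@]1(CC[C@H](O[Si](C)(C)C(C)(C)C)[C@@](C)(O)[C@@H](O)[C@@H]1O[Si](CC)(CC)CC)COC3=O | intermediate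
31 | C5 mesylate of 30 | C1C(=O)[C@]23C[C@H]1CC[C@H]2[C@@]1(CC[C@H](O[Si](C)(C)C(C)(C)C)[C@@](C)(O)[C@@H](OS(C)(=O)=O)[C@@H]1O[Si](CC)(CC)CC)COC3=O | intermediate
32 | C4 acetate C5 mesylate | C1C(=O)[C@]23C[C@H]1CC[C@H]2[C@@]1(CC[C@H](O[Si](C)(C)C(C)(C)C)[C@@](C)(OC(C)=O)[C@@H](OS(C)(=O)=O)[C@@H]1O[Si](CC)(CC)CC)COC3=O | intermediate
33 | α-methylene ketone (C16=C17) of 32 | C=C1C(=O)[C@]23C[C@H]1CC[C@H]2[C@@]1(CC[C@H](O[Si](C)(C)C(C)(C)C)[C@@](C)(OC(C)=O)[C@@H](OS(C)(=O)=O)[C@@H]1O[Si](CC)(CC)CC)COC3=O | intermediate
34 | C6 alcohol: 33 with free C6-OH trans to C5-OMs | C=C1C(=O)[C@]23C[C@H]1CC[C@H]2[C@@]1(CC[C@H](O[Si](C)(C)C(C)(C)C)[C@@](C)(OC(C)=O)[C@@H](OS(C)(=O)=O)[C@@H]1O)COC3=O | intermediate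
35 | chloro(ethyl)aluminium C6 alkoxide of 34 | C=C1C(=O)[C@]23C[C@H]1CC[C@H]2[C@@]1(CC[C@H](O[Si](C)(C)C(C)(C)C)[C@@](C)(OC(C)=O)[C@@H](OS(C)(=O)=O)[C@@H]1O[Al](Cl)CC)COC3=O | intermediate (not isolated)
36 | 3-O-tert-butyldimethylsilyl ether of the target | C=C1C(=O)[C@]23C[C@H]1CC[C@H]2[C@@]1(CC[C@H](O[Si](C)(C)C(C)(C)C)[C@@](C)(OC(C)=O)[C@H]1C=O)COC3=O | intermediate
37 | CNP0199571.1 | C=C1C(=O)[C@]23C[C@H]1CC[C@H]2[C@@]1(CC[C@H](O)[C@@](C)(OC(C)=O)[C@H]1C=O)COC3=O | target

**Step count and risks**

Total step count: 24. Longest linear sequence: 24 steps (the route is fully linear from 1).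

Steps most likely to fail:

Step 9 (ring-closing metathesis). What may go wrong: slow loading of the ruthenium carbene on the 1,1-disubstituted alkene next to the silyl ether, together with the neopentyl position of the vinyl carbinol, lets intermolecular metathesis and catalyst decay outrun ring closure. Fallback, setting out from 13 and coming back at 17: the order of ring closure and quaternisation is exchanged. Ring-closing metathesis of 13, in which C10 still carries hydrogen, with the same catalyst should give methyl (1R,2S,5S)-5-(tert-butyldimethylsilyloxy)-2-hydroxy-4-methylcyclohept-3-ene-1-carboxylate F1. LiN(iPr)2 (2.3 equiv, THF, −78 to −20 °C) should convert it into the dilithium alkoxide–enolate of F1, F2. Formaldehyde should then enter trans to the chelated C6 alkoxide, as in Fráter–Seebach alkylations of cyclic β-hydroxy esters, and give 17.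

Step 16 (palladium-mediated cycloalkenylation). What may go wrong: carbon–carbon bond formation at C12 in place of C13 (bicyclo[2.2.2]octanone), or loss of the enol silane by protodesilylation before carbopalladation. Fallback, setting out from 24 and coming back at 29: the site of closure is fixed by a substituent and the bond is made by a radical.
- Diels–Alder reaction of 24 with 2-chlorobuta-1,3-diene (ZnCl2, CH2Cl2) should give the 12-chloro Diels–Alder adduct F3, chlorine para to C8.
- LiN(SiMe3)2 and chlorotrimethylsilane (THF, −78 °C) should give the trimethylsilyl enol ether of F3, F4.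
- N-Bromosuccinimide should give the bromomethyl ketone F5.
- Bu3SnH and AIBN (benzene, 80 °C) should close the ring 5-exo-trig at the unsubstituted alkene carbon C13, because this leaves the chlorine-stabilised radical at C12, and give the 12-chloro bicyclo[3.2.1]octanone F6.
- Further Bu3SnH (AIBN, toluene, 110 °C) removes the chlorine and gives 29.

Step 23 (ring contraction). What may go wrong: if the alkyl shift needs warming, transfer of ethyl or hydride from aluminium to the exocyclic enone or to the new aldehyde, or closure of the C6 alkoxide onto C5 from a diaxial conformer, competes with migration of C10. Fallback, setting out from 32 and coming back at 37: the contraction is run before the enone exists and without an organometallic, and the aldehyde is masked while the methylene group is introduced.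
- HF·pyridine (pyridine, THF) on 32 should give the C6 alcohol lacking the exocyclic methylene, F7.
- Buffered solvolytic pinacol-type rearrangement of the hydroxy mesylate (LiClO4, CaCO3, THF, 50 °C) should give the ring-contracted keto aldehyde F8.
- Trimethyl orthoformate with pyridinium p-toluenesulfonate in MeOH should give the dimethyl acetal F9.
- Methylenation under the conditions of step 21 should give the α-methylene ketone acetal F10.
- Aqueous HF in MeCN should then cleave acetal and silyl ether together and give 37.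

**Further compounds**

F1 | step 9 | methyl (1R,2S,5S)-5-(tert-butyldimethylsilyloxy)-2-hydroxy-4-methylcyclohept-3-ene-1-carboxylate | COC(=O)[C@@H]1CC[C@H](O[Si](C)(C)C(C)(C)C)C(C)=C[C@@H]1O
F2 | step 9 | dilithium alkoxide–enolate of F1 | [Li+].[Li+].COC([O-])=C1CC[C@H](O[Si](C)(C)C(C)(C)C)C(C)=C[C@@H]1[O-]
F3 | step 16 | 12-chloro Diels–Alder adduct (26 with Cl on C12) | CC(=O)[C@]12CC=C(Cl)C[C@H]1[C@@]3(CC[C@H](O[Si](C)(C)C(C)(C)C)C(C)=C[C@@H]3O[Si](CC)(CC)CC)COC2=O
F4 | step 16 | trimethylsilyl enol ether of F3 | C=C(O[Si](C)(C)C)[C@]12CC=C(Cl)C[C@H]1[C@@]3(CC[C@H](O[Si](C)(C)C(C)(C)C)C(C)=C[C@@H]3O[Si](CC)(CC)CC)COC2=O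
F5 | step 16 | bromomethyl ketone of F3 | BrCC(=O)[C@]12CC=C(Cl)C[C@H]1[C@@]3(CC[C@H](O[Si](C)(C)C(C)(C)C)C(C)=C[C@@H]3O[Si](CC)(CC)CC)COC2=O
F6 | step 16 | 12-chloro bicyclo[3.2.1]octanone (29 with Cl on C12, C12 configuration not defined) | C1C(=O)[C@]23C[C@H]1C(Cl)C[C@H]2[C@@]1(CC[C@H](O[Si](C)(C)C(C)(C)C)C(C)=C[C@@H]1O[Si](CC)(CC)CC)COC3=O
F7 | step 23 | C6 alcohol lacking the exocyclic methylene (32 without the triethylsilyl group) | C1C(=O)[C@]23C[C@H]1CC[C@H]2[C@@]1(CC[C@H](O[Si](C)(C)C(C)(C)C)[C@@](C)(OC(C)=O)[C@@H](OS(C)(=O)=O)[C@@H]1O)COC3=O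
F8 | step 23 | ring-contracted keto aldehyde (36 without C17) | C1C(=O)[C@]23C[C@H]1CC[C@H]2[C@@]1(CC[C@H](O[Si](C)(C)C(C)(C)C)[C@@](C)(OC(C)=O)[C@H]1C=O)COC3=O
F9 | step 23 | dimethyl acetal of F8 | C1C(=O)[C@]23C[C@H]1CC[C@H]2[C@@]1(CC[C@H](O[Si](C)(C)C(C)(C)C)[C@@](C)(OC(C)=O)[C@H]1C(OC)OC)COC3=O
F10 | step 23 | α-methylene ketone acetal (dimethyl acetal of 36) | C=C1C(=O)[C@]23C[C@H]1CC[C@H]2[C@@]1(CC[C@H](O[Si](C)(C)C(C)(C)C)[C@@](C)(OC(C)=O)[C@H]1C(OC)OC)COC3=O
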